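**Retrosynthetic overview**
1. Target 11 ⇒ fluoride desilylation and closure of the pyranone O1–C2 bond (C–O ring closure, the key step) from the o-hydroxyaryl 1,3-diketone 8.
2. 8 ⇒ C-acylation of the methyl ketone of diprenylphloracetophenone 3 with the bis-silylated resorcyloyl chloride 6.
3. 3 ⇒ 2,4,6-trihydroxyacetophenone 1 + two prenyl bromide 2 (double C-prenylation; C3 and C5 are equivalent).
4. 6 ⇒ 2,4-dihydroxybenzoic acid 4 (persilylation, then silyl ester → acid chloride).
5. Ring order: the A and B rings are bought; the only ring formed is the γ-pyranone C ring, in the last step.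

Assumption: the target has no stereocentre and no stereogenic double bond (both prenyl alkenes end in a gem-dimethyl group), so it is achiral and no stereocontrol is needed.

**Route**

Step 1
Reactants: 1 2,4,6-trihydroxyacetophenone; 2 prenyl bromide (2.2 equiv)
Product: 3 1-[2,4,6-trihydroxy-3,5-bis(3-methylbut-2-en-1-yl)phenyl]ethan-1-one
Conditions: 10% aq. KOH, 0 °C → rt
Reagents that add atoms: none
Why: Double C-prenylation of the phloroglucinol phenolate (ambident-phenolate C-alkylation, as used for deoxyhumulones); water favours attack through carbon, and since C3 and C5 are the only free and equivalent ring carbons the di-C-prenyl product is one regioisomer (mono-prenyl material is recycled).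

Step 2
Reactants: 4 2,4-dihydroxybenzoic acid
Product: 5 tert-butyldimethylsilyl 2,4-bis[(tert-butyldimethylsilyl)oxy]benzoate
Conditions: TBSCl (3.6 equiv), imidazole, DMF, rt → 45 °C
Reagents that add atoms: tert-butyldimethylsilyl chloride, CC(C)(C)[Si](C)(C)Cl
Why: Exhaustive silylation (TBSCl/imidazole) masks both B-ring phenols with groups that survive LiHMDS and are later removed by fluoride without acid.

Step 3
Reactants: 5 tert-butyldimethylsilyl 2,4-bis[(tert-butyldimethylsilyl)oxy]benzoate
Product: 6 2,4-bis[(tert-butyldimethylsilyl)oxy]benzoyl chloride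
Conditions: (COCl)2 (1.3 equiv), cat. DMF, CH2Cl2, 0 °C → rt; used crude
Reagents that add atoms: oxalyl chloride, O=C(Cl)C(=O)Cl
Why: Wissner-type conversion of a silyl ester into the acid chloride by the Vilsmeier reagent; TBSCl leaves instead of HCl, so the aryl silyl ethers stay on.

Step 4
Reactants: 3 1-[2,4,6-trihydroxy-3,5-bis(3-methylbut-2-en-1-yl)phenyl]ethan-1-one; 6 2,4-bis[(tert-butyldimethylsilyl)oxy]benzoyl chloride
Product: 8 1-[2,4-bis(tert-butyldimethylsilyloxy)phenyl]-3-[2,4,6-trihydroxy-3,5-bis(3-methylbut-2-en-1-yl)phenyl]propane-1,3-dione, via tetralithium polyanion of the acetophenone 7 (not isolated)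
Conditions: LiHMDS (5.2 equiv), THF, −78 → −10 °C; then 6, −78 °C → rt; cold 1 M HCl to pH 4
Reagents that add atoms: none
Why: Cushman-type polyanion acylation (crossed Claisen C-acylation): with all three phenols lithiated the ketone enolate carbon is the most nucleophilic site, the fifth equivalent of base takes up the acidic diketone proton, and any O-aroyl ester would reach the same diketone by Baker–Venkataraman acyl shift.

Step 5
Reactants: 8 1-[2,4-bis(tert-butyldimethylsilyloxy)phenyl]-3-[2,4,6-trihydroxy-3,5-bis(3-methylbut-2-en-1-yl)phenyl]propane-1,3-dione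
Product: 11 2-(2,4-dihydroxyphenyl)-5,7-dihydroxy-6,8-bis(3-methylbut-2-en-1-yl)-4H-chromen-4-one, via pyrrolidine enaminone of the diketone 9 (not isolated), via bis-silyl flavone 10 (not isolated)
Conditions: pyrrolidine (20 mol%), PhCO2H (20 mol%), MeCN, 45 °C; then KHF2 (3 equiv), MeOH, rt
Reagents that add atoms: none
Why: Proposed new method: aminocatalytic cyclodehydration, in which pyrrolidinium benzoate condenses with the less hindered B-ring-side carbonyl to give the β-enaminone 9, the neighbouring A-ring phenol adds 6-endo to the β-carbon and pyrrolidine is expelled (oxa-Michael addition–elimination), forming the O1–C2 bond irreversibly as the aromatic 4-pyranone in a near-neutral buffer where o-prenylphenols do not close to chromans (the same buffer can also dehydrate the cyclic hemiketal by E1cB to the same product); the closest known reaction types are the ring closure of o-hydroxyaryl enaminones to chromones and the pyrrolidine-catalysed Kabbe chromanone condensation; KHF2/MeOH then cleaves the two aryl silyl ethers (known phenol-selective desilylation), and because the two ortho hydroxyls of 8 are equivalent only one flavone can form.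

**Compound list**
1 | 1-(2,4,6-trihydroxyphenyl)ethan-1-one (2,4,6-trihydroxyacetophenone) | CC(=O)c1c(O)cc(O)cc1O | starting material
2 | 1-bromo-3-methylbut-2-ene (prenyl bromide) | CC(C)=CCBr | starting material
3 | 1-[2,4,6-trihydroxy-3,5-bis(3-methylbut-2-en-1-yl)phenyl]ethan-1-one | CC(=O)c1c(O)c(CC=C(C)C)c(O)c(CC=C(C)C)c1O | intermediate
4 | 2,4-dihydroxybenzoic acid | OC(=O)c1ccc(O)cc1O | starting material
5 | tert-butyldimethylsilyl 2,4-bis[(tert-butyldimethylsilyl)oxy]benzoate | CC(C)(C)[Si](C)(C)OC(=O)c1ccc(O[Si](C)(C)C(C)(C)C)cc1O[Si](C)(C)C(C)(C)C | intermediate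
6 | 2,4-bis[(tert-butyldimethylsilyl)oxy]benzoyl chloride | O=C(Cl)c1ccc(O[Si](C)(C)C(C)(C)C)cc1O[Si](C)(C)C(C)(C)C | intermediate
7 | tetralithium salt of 3 (three phenoxides and the ketone enolate) | [Li+].[Li+].[Li+].[Li+].C=C([O-])c1c([O-])c(CC=C(C)C)c([O-])c(CC=C(C)C)c1[O-] | intermediate
8 | 1-[2,4-bis(tert-butyldimethylsilyloxy)phenyl]-3-[2,4,6-trihydroxy-3,5-bis(3-methylbut-2-en-1-yl)phenyl]propane-1,3-dione (in equilibrium with its enol and cyclic hemiketal) | CC(C)=CCc1c(O)c(CC=C(C)C)c(O)c(C(=O)CC(=O)c2ccc(O[Si](C)(C)C(C)(C)C)cc2O[Si](C)(C)C(C)(C)C)c1O | intermediate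
9 | (E)-3-[2,4-bis(tert-butyldimethylsilyloxy)phenyl]-3-(pyrrolidin-1-yl)-1-[2,4,6-trihydroxy-3,5-bis(3-methylbut-2-en-1-yl)phenyl]prop-2-en-1-one (drawn as E; the geometry is lost on ring closure) | CC(C)=CCc1c(O)c(CC=C(C)C)c(O)c(C(=O)/C=C(/N2CCCC2)c2ccc(O[Si](C)(C)C(C)(C)C)cc2O[Si](C)(C)C(C)(C)C)c1O | intermediate
10 | 2-[2,4-bis(tert-butyldimethylsilyloxy)phenyl]-5,7-dihydroxy-6,8-bis(3-methylbut-2-en-1-yl)-4H-chromen-4-one | CC(C)=CCc1c(O)c(CC=C(C)C)c2oc(-c3ccc(O[Si](C)(C)C(C)(C)C)cc3O[Si](C)(C)C(C)(C)C)cc(=O)c2c1O | intermediate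
11 | 2-(2,4-dihydroxyphenyl)-5,7-dihydroxy-6,8-bis(3-methylbut-2-en-1-yl)-4H-chromen-4-one | CC(C)=CCc1c(O)c(CC=C(C)C)c2oc(-c3ccc(O)cc3O)cc(=O)c2c1O | target

**Totals**
Total step count: 5. Longest linear sequence: 4 steps (4 → 5 → 6 → 8 → 11).

**Steps most likely to fail**

Step 5 (the new amine-catalysed ring closure). The enaminone of a hindered diaryl diketone may form too slowly, or the amine may cleave the diketone by retro-Claisen. The fallback sets out from 8 and drops covalent amine catalysis and the one-pot format. It uses the classical specific-acid closure of the Baker–Venkataraman end-game instead: protonation of the cyclic hemiketal and loss of water in NaOAc-buffered AcOH at 100 °C, a known reaction. It comes back to the route at 10, which is isolated and then desilylated with KHF2/MeOH as in the second stage of step 5 to give 11. This fallback makes no new compound (F0).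

Step 1 (double C-prenylation). O-alkylation, mono-prenylation and gem-diprenylation with dearomatisation compete, so the yield of 3 is modest. The fallback sets out from 1 and replaces phenolate alkylation by Friedel–Crafts prenylation of the neutral phenol with 2-methylbut-3-en-2-ol and BF3·OEt2 in dioxane at rt. The neutral phenol cannot be dearomatised by gem-dialkylation. It comes back at 3. This fallback makes no new compound (F0).

Step 4 (polyanion acylation). The tetra-anion may be poorly soluble, or the hindered ortho-silyloxy acid chloride may O-acylate. The fallback sets out from 3 and uses a protect-first Baker–Venkataraman sequence: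
- MOMCl and i-Pr2NEt in CH2Cl2 cap two of the three phenols to give 1-[2-hydroxy-4,6-bis(methoxymethoxy)-3,5-bis(3-methylbut-2-en-1-yl)phenyl]ethan-1-one F1.
- The remaining chelated phenol is aroylated with 6 (pyridine, DMAP) to give the aryl ester 2-acetyl-3,5-bis(methoxymethoxy)-4,6-bis(3-methylbut-2-en-1-yl)phenyl 2,4-bis[(tert-butyldimethylsilyl)oxy]benzoate F2.
- LiHMDS in THF brings about the O→C acyl shift to 1-[2,4-bis(tert-butyldimethylsilyloxy)phenyl]-3-[2-hydroxy-4,6-bis(methoxymethoxy)-3,5-bis(3-methylbut-2-en-1-yl)phenyl]propane-1,3-dione F3.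
- Dilute HCl in MeOH at 45 °C closes the pyranone and removes both MOM groups, while the aryl silyl ethers largely survive.

It comes back at 10, which is desilylated with KHF2/MeOH as in step 5.

**Further compounds**
F1 | step 4 | 1-[2-hydroxy-4,6-bis(methoxymethoxy)-3,5-bis(3-methylbut-2-en-1-yl)phenyl]ethan-1-one | CC(=O)c1c(O)c(CC=C(C)C)c(OCOC)c(CC=C(C)C)c1OCOC
F2 | step 4 | 2-acetyl-3,5-bis(methoxymethoxy)-4,6-bis(3-methylbut-2-en-1-yl)phenyl 2,4-bis[(tert-butyldimethylsilyl)oxy]benzoate | CC(=O)c1c(OC(=O)c2ccc(O[Si](C)(C)C(C)(C)C)cc2O[Si](C)(C)C(C)(C)C)c(CC=C(C)C)c(OCOC)c(CC=C(C)C)c1OCOC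
F3 | step 4 | 1-[2,4-bis(tert-butyldimethylsilyloxy)phenyl]-3-[2-hydroxy-4,6-bis(methoxymethoxy)-3,5-bis(3-methylbut-2-en-1-yl)phenyl]propane-1,3-dione | CC(C)=CCc1c(O)c(C(=O)CC(=O)c2ccc(O[Si](C)(C)C(C)(C)C)cc2O[Si](C)(C)C(C)(C)C)c(OCOC)c(CC=C(C)C)c1OCOC
F0 | step 1 | none | none
F0 | step 5 | none | none
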